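## Analysis of the target

The target 20 is a labdane-type diterpenoid: a decalin (ring A = C1–C5 and C10, ring B = C5–C10) with a gem-dimethyl group on C4, an angular methyl (C20) on C10, a tertiary carbinol carrying the methyl C17 on C8, and on C9 a C11–C15 chain that has a methyl-bearing stereocentre at C13 and ends in a primary acetate. Four contiguous ring stereocentres (C5, C10, C9, C8; 4aS, 8aR, 1R, 2R in naphthalene numbering) and the remote C13 (S) must be controlled. The C5 hydrogen and the C10 methyl are cis, so the decalin is cis-fused, unlike the common trans-labdanes; the C9 hydrogen and the C8 hydroxyl lie on that same face, and the chain, the C8 methyl and the ring A bonds C5–C4 and C10–C1 lie on the other. C13 is separated from the ring by two methylene groups and cannot be induced from it, so it has to arrive in an enantiopure chain piece. The sensitive groups are the tertiary C8 alcohol, which dehydrates readily toward C7 or C9 under acid, and the acetate, which tolerates neither hydride nor organometallic reagents and must therefore come last. The difficulty lies in the quaternary C10 with the neopentyl C9 beside it, in C5 being flanked by two fully substituted carbons, and in the cis relationship of H9 and the C8 hydroxyl, which a carbonyl addition at C8 does not deliver reliably. The feature the plan exploits is ring B: its methyls on C8 and C10 flank C9 exactly as the methyls of 2,6-dimethyl-1,4-benzoquinone 1 flank one carbonyl, and it is cis-fused to a ring A whose only substituents are the two C4 methyls, the pattern that 4-methylpenta-1,3-diene 2 leaves when it adds across a methyl-bearing double bond of 1.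

## Retrosynthetic reasoning

**C15–O acetyl bond.** Target 20 is cut first at the ester, because the acetate cannot coexist with the organomagnesium and hydride chemistry used earlier. The precursor is diol 19, whose primary C15 hydroxyl is far more accessible than the tertiary C8 hydroxyl, so monoacetylation needs no protecting group. Diol 19 comes from silyl ether 18 by desilylation; the silyl group carries the C15 oxygen through the route.

**C8–O and C9–H bonds.** In 18 the C8 hydroxyl and the C9 hydrogen are cis on neighbouring carbons, which is the signature of a syn hydration of a C8=C9 double bond. Cutting both bonds gives tetrasubstituted alkene 16. This is preferred to methyl addition to a C8 ketone, which would have to approach from the face of the C9 chain. The forward hydroboration–oxidation must place boron on C8 (alkylborane 17), the alkene carbon not attached to quaternary C10, and must add from the face of H5 and the C10 methyl. Ring A is folded under the other face in the cis-decalin, which should direct the addition.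

**C9–C11 bond.** With C9 sp2, the whole side chain is removed: alkene 16 goes back to enol triflate 9 and Grignard reagent 15, made from bromide 14. The cut is made here because it separates the ring part from the piece holding the isolated C13 centre. It also avoids alkylating an enolate carbon next to quaternary C10; a cross-coupling at an sp2 carbon is much less sensitive to that crowding.

**The chain piece.** Bromide 14 is traced through alcohol 13, silyl ether ester 12 and hydroxy ester 11 to half-ester 10. The two ends of 10 differ chemically, so the acid end becomes C15 and the ester end becomes C11. This fixes C13 in the required sense without any stereoselective step.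

**C9–O bond of the triflate.** Triflate 9 comes from ketone 7 through enolate 8. C10 is quaternary, so 7 can enolise only toward C8, and the C8=C9 double bond is placed without a regiochemical question.

**C6 oxygen and the ring double bonds.** Ketone 7 is traced through unsaturated ketone 6, acetate 5 and carbinol 4 to ene-dione 3. The C6 carbonyl, needed only to steer the cycloaddition, is excised by 1,2-reduction, acylation and reductive cleavage of the resulting vinylogous α-acyloxy ketone; hydrogenation then removes the two alkenes. This order is preferred to removing the oxygen after saturation. In a saturated system C5 would sit next to a free carbonyl and could epimerise, and a bulky sulfur-based derivative would have to form beside the C4 gem-dimethyl group. Here C5 stops being enolisable in the first step after the cycloaddition.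

**C1–C10 and C4–C5 bonds (ring A).** Ene-dione 3 is cut across ring A into quinone 1 and diene 2. No other cut gives two commercial pieces while also delivering C17, C20 and the gem-dimethyl group at their final oxidation level and making the cis fusion a mechanistic consequence. The forward [4+2] reaction has to join the CH2 terminus of 2 to the methyl-bearing carbon of 1 (C10) and the CMe2 terminus to C5, on one face of the quinone, under a chiral boron Lewis acid that selects that face.

## Alternatives that were turned down

**Alternative 1:** Ring A is closed last, at C3–C4, by a radical relay from a gem-dimethylcyclobutane. The disconnection cuts C3–C4 and reconnects C4 to C7, leading to bicyclo[3.1.1]heptanone A1, in which C4 bridges C5 and C7 and C10 carries the methyl and a 2-chloroallyl group. In the forward step the tin radical from Bu3SnH would add to the C8 carbonyl oxygen and the ketyl would open the strained C4–C7 bond. The tertiary C4 radical would then add to the terminal carbon C3 of the chloroallyl group in a 6-endo closure, and more Bu3SnH would remove the chlorine to give 9-alkyl cis-decalin-8-one A2.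
- For it: the gem-dimethyl carbon and the C5 configuration come from the terpene chiral pool, ring strain drives the fragmentation, the chain is already attached, and the tether enforces the cis fusion. On the gem-dimethyl group it is at least as good as the chosen plan, since no reluctant diene is involved.
- Against it: A1 is itself a demanding target. Quaternary C10 and the C9 centre must be set on the bicycle, where reagents approach anti to the CMe2 bridge, and it is not clear that this gives the needed C10 configuration. The cascade needs stoichiometric tin, and simple reduction of the C4 radical competes with the 6-endo addition. A2 then still requires a methyl nucleophile to attack C8 from the face occupied by the C9 chain.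
- Comparison: it is longer before its key step and leaves C8 to a diastereoselective carbonyl addition. The chosen route sets C8 and C9 together by one syn addition and places its main risk in the first step, on commercial materials.

**Alternative 2:** Ring B is closed by a carbene. Cutting C9–C10 and C1–C9 leads to diazoketone A3, a 2,6,6-trimethylcyclohex-2-enyl ring (ring A with C1=C10) bearing the C6–C9 chain on C5. Rh2(OAc)4 would generate the C9 carbenoid, which the tether delivers across C1=C10 to give tricyclic cyclopropyl ketone A4. Later reductive opening of C1–C9 would leave the C10 methyl quaternary and an enolate at C9 for attaching the chain.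
- For it: A3 is a few steps from a chiral-pool carboxylic acid, intramolecular cyclopropanation of trisubstituted alkenes by dirhodium carbenoids is dependable, and the tether forces the cis fusion. The way to the decalin core is probably shorter than in the chosen plan. On step count and on reliability of the key step this alternative is the stronger one.
- Against it: the cyclopropane must break at C1–C9 and not at C9–C10, although the latter gives the more substituted centre. The chain has to be attached by alkylating an enolate carbon next to quaternary C10. The C8 carbinol must again be made by methyl addition from the face of the new C9 substituent.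
- Comparison: in exchange for the extra steps, the chosen route uses a cross-coupling in place of the neopentyl alkylation and one syn hydroboration in place of two separate stereochemical events at C9 and C8.

**Alternative 3:** Ring B is made by a Diels–Alder reaction between (E)-enal A5 and 1-amino-3-siloxydiene A6. The aldehyde carbon of A5 is the future C20; its β-carbon (C9) carries the C11–C15 chain and its α-carbon (C10) a homoprenyl group (C1–C4). Under the chiral trivalent chromium complex (salen)Cr(SbF6), C5–C10 and C8–C9 would form, and acidic work-up would give cyclohexenone A7.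
- For it: quaternary C10 and C9 are set in one catalytic enantioselective step, the chain is present from the start, and the C5=C6–C7 enone is placed for closing ring A onto C5 from the homoprenyl alkene. It matches the chosen plan in using asymmetric catalysis for C10 and is stronger in having C9 and the chain in place at once.
- Against it: A7 has its oxygen on C7, whereas the target needs a methyl carbinol on C8, so a carbonyl transposition or an equivalent multi-step adjustment is required. C20 is an aldehyde that must be reduced to a methyl group. Ring A and C5 are still to be made, so the cis fusion depends on a further cyclisation. A5 is an α-branched, β-substituted enal, a sluggish dienophile class.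
- Comparison: it is clearly longer after its key step. The cycloaddition of the chosen route delivers C17, C20 and the gem-dimethyl group at the correct oxidation level and the cis fusion directly.

Key step: step 1

Assumption: the (S)-configured oxazaborolidinium cation is taken to be the enantiomer that leads to the (4aS,8aR) adduct 3, as its binding model predicts; the (R)-catalyst would be used instead if the sense proved opposite.

Assumption: labdane numbering (ring A = C1–C5 and C10, ring B = C5–C10) is used for positions; systematic names use naphthalene numbering.

## Route

Step 1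
Reactants: 1 2,6-dimethyl-1,4-benzoquinone; 2 4-methylpenta-1,3-diene
Product: 3 (4aS,8aR)-2,5,5,8a-tetramethyl-4a,5,8,8a-tetrahydronaphthalene-1,4-dione
Conditions: 2 (4 equiv, distilled after removal of 2-methylpenta-1,3-diene with maleic anhydride), N-protonated (S)-1-(2-methylphenyl)-3,3-diphenyltetrahydro-1H,3H-pyrrolo[1,2-c][1,3,2]oxazaborole triflimide (20 mol %, from the oxazaborolidine and Tf2NH), CH2Cl2, −78 → −30 °C
Reagents that add atoms: none
Why: Lewis-acid-catalysed, concerted but asynchronous [4+2] cycloaddition; the closest known reaction type is the oxazaborolidinium-catalysed Diels–Alder reaction of 2,6-dimethyl-1,4-benzoquinone with other dienes, so only the diene is new. The boron binds the C6 carbonyl oxygen, the more basic one (vinylogous donation from both methyls) and the only one flanked by α-C–H bonds, which makes the methyl-bearing β-carbon C10 the electrophilic terminus. The CH2 terminus of 2, which has the largest HOMO coefficient because both donor methyls sit at the other end, bonds to C10 ahead of the CMe2 terminus bonding to C5, so the regiochemistry is fixed electronically and also sterically (the two fully substituted carbons are not joined to each other). Ring A is closed in this same event through a six-membered cyclic transition state in which both new bonds (C1–C10 and C4–C5) form on one face of the quinone double bond. This suprafacial delivery makes the C5 hydrogen and the C10 methyl cis, so the cis fusion needs no further control; endo/exo is not an issue because C1 is CH2 and C4 bears two identical methyls. The absolute configuration of C5 and C10 is controlled by the catalyst: the coordinated double bond lies over a phenyl group of the cation and the diene adds to the exposed face, which for the (S)-catalyst should give (4aS,8aR). The two methyl-bearing double bonds of 1 are equivalent by symmetry, so no site selectivity is needed; regio- and enantioselectivity both follow from the single binding mode at the C6 oxygen. The limiting factor is the Z-methyl of 2, which destabilises the s-cis conformer, hence the triflimide-activated cation, excess diene and slow warming.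

Step 2
Reactants: 3 (4aS,8aR)-2,5,5,8a-tetramethyl-4a,5,8,8a-tetrahydronaphthalene-1,4-dione
Product: 4 (4aS,8aR)-4-hydroxy-2,5,5,8a-tetramethyl-4a,5,8,8a-tetrahydronaphthalen-1(4H)-one (C6 carbinol; configuration at C6 immaterial)
Conditions: NaBH4 (1 equiv), CeCl3·7H2O (1 equiv), MeOH/CH2Cl2, −78 °C
Reagents that add atoms: none
Why: Luche 1,2-reduction of an ene-dione; the cerium salt activates the more basic C6 carbonyl and hydride reaches it past the C5 hydrogen, whereas the C9 carbonyl is screened on both faces by the substituents of quaternary C10 and by the C8 methyl. The new C6 centre is removed in step 4, and the reduction takes away the only carbonyl that could epimerise C5.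

Step 3
Reactants: 4 (4aS,8aR)-4-hydroxy-2,5,5,8a-tetramethyl-4a,5,8,8a-tetrahydronaphthalen-1(4H)-one
Product: 5 (4aS,8aR)-4-acetoxy-2,5,5,8a-tetramethyl-4a,5,8,8a-tetrahydronaphthalen-1(4H)-one
Conditions: Ac2O, DMAP (cat.), pyridine, CH2Cl2, 0 °C → rt
Reagents that add atoms: acetic anhydride, CC(=O)OC(C)=O
Why: DMAP-catalysed acylation of a secondary allylic alcohol; it turns the γ-oxygen into a leaving group for the reductive cleavage and touches no stereocentre that is kept.

Step 4
Reactants: 5 (4aS,8aR)-4-acetoxy-2,5,5,8a-tetramethyl-4a,5,8,8a-tetrahydronaphthalen-1(4H)-one
Product: 6 (4aS,8aR)-2,5,5,8a-tetramethyl-4a,5,8,8a-tetrahydronaphthalen-1(2H)-one (C6=C7 and C2=C3 alkenes; C8 epimers)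
Conditions: Zn dust, AcOH, rt → 50 °C
Reagents that add atoms: none
Why: Zinc reduction of a γ-acyloxy enone (vinylogous α-acetoxy ketone cleavage): two-electron reduction of the C9 enone expels acetate from C6, and the dienolate is protonated mainly at C8, so C6 is deoxygenated while the C9 carbonyl stays. The alkene position (some C7=C8 isomer may form) and the C8 configuration are erased in steps 5 and 6.

Step 5
Reactants: 6 (4aS,8aR)-2,5,5,8a-tetramethyl-4a,5,8,8a-tetrahydronaphthalen-1(2H)-one
Product: 7 (4aS,8aR)-2,5,5,8a-tetramethyloctahydronaphthalen-1(2H)-one (cis-fused; C8 epimers)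
Conditions: H2 (1–3 atm), 10% Pd/C, EtOAc, rt
Reagents that add atoms: none
Why: Heterogeneous hydrogenation of two disubstituted alkenes; neither ring-fusion centre is α to a carbonyl with a hydrogen to lose, so the cis fusion is safe, and C8 is obtained as an epimer mixture that becomes sp2 in step 6.

Step 6
Reactants: 7 (4aS,8aR)-2,5,5,8a-tetramethyloctahydronaphthalen-1(2H)-one
Product: 9 (4aS,8aR)-2,5,5,8a-tetramethyl-3,4,4a,5,6,7,8,8a-octahydronaphthalen-1-yl trifluoromethanesulfonate, via potassium enolate 8 (not isolated)
Conditions: KHMDS, THF, −78 → 0 °C; PhNTf2, −78 °C → rt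
Reagents that add atoms: N-phenylbis(trifluoromethanesulfonimide), O=S(=O)(N(c1ccccc1)S(=O)(=O)C(F)(F)F)C(F)(F)F
Why: Enolate O-sulfonylation; C10 is quaternary, so deprotonation can occur only at C8 and gives the tetrasubstituted C8=C9 enolate regiospecifically, as known for 2,2,6-trisubstituted cyclohexanones.

Step 7
Reactants: 10 methyl hydrogen (R)-3-methylglutarate
Product: 11 methyl (R)-5-hydroxy-3-methylpentanoate
Conditions: BH3·SMe2, THF, −10 °C → rt; then MeOH
Reagents that add atoms: none
Why: Chemoselective borane reduction of a carboxylic acid (through the acyloxyborane) in the presence of a methyl ester; it differentiates the two ends of the glutarate, and C13 is not at an acidic position.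

Step 8
Reactants: 11 methyl (R)-5-hydroxy-3-methylpentanoate
Product: 12 methyl (R)-5-(tert-butyldimethylsilyloxy)-3-methylpentanoate
Conditions: TBSCl, imidazole, DMF, 0 °C → rt
Reagents that add atoms: tert-butyldimethylsilyl chloride, CC(C)(C)[Si](C)(C)Cl
Why: Imidazole-mediated silylation of the primary alcohol, done on the crude hydroxy ester before it can lactonise.

Step 9
Reactants: 12 methyl (R)-5-(tert-butyldimethylsilyloxy)-3-methylpentanoate
Product: 13 (S)-5-(tert-butyldimethylsilyloxy)-3-methylpentan-1-ol
Conditions: LiAlH4, Et2O, 0 °C; aq NaOH work-up
Reagents that add atoms: none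
Why: Hydride reduction of the ester to the primary alcohol; the silyl ether is inert at 0 °C (the descriptor changes only through the priority rules).

Step 10
Reactants: 13 (S)-5-(tert-butyldimethylsilyloxy)-3-methylpentan-1-ol
Product: 14 [(3R)-5-bromo-3-methylpentyl]oxy(tert-butyl)dimethylsilane
Conditions: CBr4, PPh3, CH2Cl2, 0 °C → rt
Reagents that add atoms: carbon tetrabromide, BrC(Br)(Br)Br
Why: Appel bromination of a primary alcohol under neutral conditions; the bromide is chosen over the iodide because it forms the Grignard reagent with less Wurtz coupling.

Step 11
Reactants: 9 (4aS,8aR)-2,5,5,8a-tetramethyl-3,4,4a,5,6,7,8,8a-octahydronaphthalen-1-yl trifluoromethanesulfonate; 14 [(3R)-5-bromo-3-methylpentyl]oxy(tert-butyl)dimethylsilane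
Product: 16 tert-butyldimethyl{[(3S)-3-methyl-5-[(4aS,8aR)-2,5,5,8a-tetramethyl-3,4,4a,5,6,7,8,8a-octahydronaphthalen-1-yl]pentyl]oxy}silane, via Grignard reagent 15 (not isolated)
Conditions: 14, Mg, THF, rt → 40 °C; then 9, Fe(acac)3 (10 mol %), THF/NMP, −30 → 0 °C
Reagents that add atoms: none
Why: Iron-catalysed Kumada-type cross-coupling of an alkenyl triflate with a primary alkyl Grignard reagent; the low-valent iron species formed in situ couples faster than β-hydride elimination of the alkyl group, so the C9–C11 bond forms with the double bond held at C8=C9. The silyl ether and the remote C13 centre are not affected.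

Step 12
Reactants: 16 tert-butyldimethyl{[(3S)-3-methyl-5-[(4aS,8aR)-2,5,5,8a-tetramethyl-3,4,4a,5,6,7,8,8a-octahydronaphthalen-1-yl]pentyl]oxy}silane
Product: 18 (1R,2R,4aS,8aR)-1-[(3S)-5-(tert-butyldimethylsilyloxy)-3-methylpentyl]-2,5,5,8a-tetramethyldecahydronaphthalen-2-ol, via alkylborane 17 (not isolated)
Conditions: BH3·THF (5 equiv), THF, 0 °C → rt (not above 40 °C); then NaOH, H2O2, H2O, 0 °C → rt
Reagents that add atoms: hydrogen peroxide, OO
Why: Hydroboration–oxidation of a tetrasubstituted cycloalkene; H–B adds syn with boron on C8, the carbon not attached to quaternary C10, and from the face of H5 and the C10 methyl, because in the reactive half-chair the C10 methyl is pseudoequatorial while C1 of ring A sits pseudoaxially over the other face. Oxidation with retention then gives the C8 hydroxyl cis to H9, which sets C8 and C9 together.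

Step 13
Reactants: 18 (1R,2R,4aS,8aR)-1-[(3S)-5-(tert-butyldimethylsilyloxy)-3-methylpentyl]-2,5,5,8a-tetramethyldecahydronaphthalen-2-ol
Product: 19 (1R,2R,4aS,8aR)-1-[(3S)-5-hydroxy-3-methylpentyl]-2,5,5,8a-tetramethyldecahydronaphthalen-2-ol
Conditions: TBAF, THF, 0 °C → rt
Reagents that add atoms: none
Why: Fluoride cleavage of a primary silyl ether; the tertiary alcohol is inert to these non-acidic conditions.

Step 14
Reactants: 19 (1R,2R,4aS,8aR)-1-[(3S)-5-hydroxy-3-methylpentyl]-2,5,5,8a-tetramethyldecahydronaphthalen-2-ol
Product: 20 (3S)-5-[(1R,2R,4aS,8aR)-2-hydroxy-2,5,5,8a-tetramethyldecahydronaphthalen-1-yl]-3-methylpentyl acetate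
Conditions: Ac2O, pyridine, CH2Cl2, 0 °C → rt
Reagents that add atoms: acetic anhydride, CC(=O)OC(C)=O
Why: Acylation selective for the primary hydroxyl; the hindered tertiary C8 hydroxyl does not acylate without DMAP or heat, so the target should be reached without protection.

## Compound list

1 | 2,6-dimethyl-1,4-benzoquinone | CC1=CC(=O)C=C(C)C1=O | starting material
2 | 4-methylpenta-1,3-diene | C=CC=C(C)C | starting material
3 | (4aS,8aR)-2,5,5,8a-tetramethyl-4a,5,8,8a-tetrahydronaphthalene-1,4-dione (cis-fused ene-dione) | O=C1C(C)=CC(=O)[C@H]2C(C)(C)C=CC[C@@]12C | intermediate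
4 | (4aS,8aR)-4-hydroxy-2,5,5,8a-tetramethyl-4a,5,8,8a-tetrahydronaphthalen-1(4H)-one (C6 configuration not defined) | O=C1C(C)=CC(O)[C@H]2C(C)(C)C=CC[C@@]12C | intermediate
5 | (4aS,8aR)-4-acetoxy-2,5,5,8a-tetramethyl-4a,5,8,8a-tetrahydronaphthalen-1(4H)-one | O=C1C(C)=CC(OC(C)=O)[C@H]2C(C)(C)C=CC[C@@]12C | intermediate
6 | (4aS,8aR)-2,5,5,8a-tetramethyl-4a,5,8,8a-tetrahydronaphthalen-1(2H)-one (C8 epimers) | O=C1C(C)C=C[C@H]2C(C)(C)C=CC[C@@]12C | intermediate
7 | (4aS,8aR)-2,5,5,8a-tetramethyloctahydronaphthalen-1(2H)-one (C8 epimers) | O=C1C(C)CC[C@H]2C(C)(C)CCC[C@@]12C | intermediate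
8 | potassium (4aS,8aR)-2,5,5,8a-tetramethyl-3,4,4a,5,6,7,8,8a-octahydronaphthalen-1-olate | [K+].[O-]C1=C(C)CC[C@H]2C(C)(C)CCC[C@@]12C | intermediate (not isolated)
9 | (4aS,8aR)-2,5,5,8a-tetramethyl-3,4,4a,5,6,7,8,8a-octahydronaphthalen-1-yl trifluoromethanesulfonate | O=S(=O)(OC1=C(C)CC[C@H]2C(C)(C)CCC[C@@]12C)C(F)(F)F | intermediate
10 | methyl hydrogen (R)-3-methylglutarate | OC(=O)C[C@@H](C)CC(=O)OC | starting material
11 | methyl (R)-5-hydroxy-3-methylpentanoate | OCC[C@@H](C)CC(=O)OC | intermediate
12 | methyl (R)-5-(tert-butyldimethylsilyloxy)-3-methylpentanoate | CC(C)(C)[Si](C)(C)OCC[C@@H](C)CC(=O)OC | intermediate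
13 | (S)-5-(tert-butyldimethylsilyloxy)-3-methylpentan-1-ol | CC(C)(C)[Si](C)(C)OCC[C@@H](C)CCO | intermediate
14 | [(3R)-5-bromo-3-methylpentyl]oxy(tert-butyl)dimethylsilane | CC(C)(C)[Si](C)(C)OCC[C@@H](C)CCBr | intermediate
15 | [(3R)-5-(tert-butyldimethylsilyloxy)-3-methylpentyl]magnesium bromide | CC(C)(C)[Si](C)(C)OCC[C@@H](C)CC[Mg]Br | intermediate (not isolated)
16 | tert-butyldimethyl{[(3S)-3-methyl-5-[(4aS,8aR)-2,5,5,8a-tetramethyl-3,4,4a,5,6,7,8,8a-octahydronaphthalen-1-yl]pentyl]oxy}silane | CC(C)(C)[Si](C)(C)OCC[C@@H](C)CCC1=C(C)CC[C@H]2C(C)(C)CCC[C@@]12C | intermediate
17 | C8 monoalkylborane from syn addition to 16 (boron on C8, hydrogen on C9, both on the face of H5 and the C10 methyl) | CC(C)(C)[Si](C)(C)OCC[C@@H](C)CC[C@@H]1[C@]2(C)CCCC(C)(C)[C@@H]2CC[C@@]1(C)B | intermediate (not isolated)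
18 | (1R,2R,4aS,8aR)-1-[(3S)-5-(tert-butyldimethylsilyloxy)-3-methylpentyl]-2,5,5,8a-tetramethyldecahydronaphthalen-2-ol | CC(C)(C)[Si](C)(C)OCC[C@@H](C)CC[C@@H]1[C@]2(C)CCCC(C)(C)[C@@H]2CC[C@@]1(C)O | intermediate
19 | (1R,2R,4aS,8aR)-1-[(3S)-5-hydroxy-3-methylpentyl]-2,5,5,8a-tetramethyldecahydronaphthalen-2-ol | OCC[C@@H](C)CC[C@@H]1[C@]2(C)CCCC(C)(C)[C@@H]2CC[C@@]1(C)O | intermediate
20 | (3S)-5-[(1R,2R,4aS,8aR)-2-hydroxy-2,5,5,8a-tetramethyldecahydronaphthalen-1-yl]-3-methylpentyl acetate | CC(=O)OCC[C@@H](C)CC[C@@H]1[C@]2(C)CCCC(C)(C)[C@@H]2CC[C@@]1(C)O | target

## Step count and least certain steps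

Total: 14 steps. Longest linear sequence: 10 steps (steps 1–6 and 11–14 from quinone 1); the chain branch is 4 steps (7–10) before the coupling.

**Step 1 (key step).** The most likely failure is a cycloaddition too slow to compete, because little of diene 2 is s-cis. The acid would then oligomerise the diene or isomerise it to 2-methylpenta-1,3-diene, which would add in its place. A stepwise cationic path would also erode the enantioselectivity.
Fallback, from 1 back to 7: the diene is replaced by allylidenecyclopropane F1, made by Wittig reaction of the ylide from cyclopropyltriphenylphosphonium bromide and KOtBu with acrolein. Its pinned-back ring removes the Z-substituent clash and its strained exocyclic alkene makes it a much better diene. The same catalysed cycloaddition would give spiro adduct F2. The conditions of steps 2–4 would then give carbinol F3, acetate F4 and unsaturated spiro ketone F5. Hydrogenation with RhCl(PPh3)3 would saturate the two alkenes without touching the three-membered ring, giving saturated spiro ketone F6. Hydrogenolysis over PtO2 in AcOH would open the cyclopropane at its unsubstituted CH2–CH2 bond and reveal the gem-dimethyl group, reaching 7 (a Swern oxidation would restore the C9 carbonyl if it were reduced as well).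

**Step 2.** The risk is poor discrimination between the two carbonyls, or double reduction, because each has a fully substituted carbon nearby (C4 beside C5 on one side, C10 on the other).
Fallback, from 3 back to 7: hydrogenation (H2, Pd/C) would saturate both alkenes to give saturated dione F7. Condensation with TsNHNH2 would take place at the C6 carbonyl, which keeps an unsubstituted α-methylene, to give mono-tosylhydrazone F8. Reduction with catecholborane followed by NaOAc·3H2O would convert C6 into CH2 and deliver 7. These steps would be run near neutrality to limit epimerisation at C5.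

**Step 11.** The risk is slow activation of the tetrasubstituted triflate next to quaternary C10, so that reduction of the triflate, S–O cleavage back to ketone 7, or homocoupling of 15 takes over.
Fallback, from 14 and 9 back to 16: elimination of 14 with KOtBu in THF would give terminal alkene F9, and hydroboration with 9-BBN would give B-alkyl borane F10. A B-alkyl Suzuki–Miyaura coupling with 9 (Pd(dppf)Cl2, AsPh3, Cs2CO3, DMF/THF/H2O), which proceeds through oxidative addition to zerovalent palladium and tolerates hindered enol triflates, would then form the C9–C11 bond and give 16.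

**Step 12.** The risk is sluggish addition to the hindered tetrasubstituted alkene. Forcing conditions would then allow migration of boron toward C17 or C7, mixed regiochemistry, or addition from the wrong face.
Fallback, from 16 back to 18: a Schenck ene reaction with singlet oxygen (O2, hν, tetraphenylporphyrin, CH2Cl2) should add oxygen to C8 on the open face while removing a hydrogen from C11, the group geminal to the bulky C10 substituent. This would give allylic hydroperoxide F11 with a C9=C11 double bond. Reduction with PPh3 would give tertiary allylic alcohol F12. Hydroxyl-directed hydrogenation with [Ir(cod)(PCy3)(py)]PF6 and H2 would then deliver hydrogen to C9 from the face of the C8 hydroxyl, giving 18 with the required cis relationship.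

## Further compounds

F1 | step 1 | allylidenecyclopropane (prop-2-en-1-ylidenecyclopropane) | C=CC=C1CC1
F2 | step 1 | spiro adduct: analogue of 3 with a spiro-cyclopropane at C4 in place of the two methyls | O=C1C(C)=CC(=O)[C@H]2C3(CC3)C=CC[C@@]12C
F3 | step 1 | C6 carbinol of F2 (C6 configuration not defined) | O=C1C(C)=CC(O)[C@H]2C3(CC3)C=CC[C@@]12C
F4 | step 1 | C6 acetate of F3 | O=C1C(C)=CC(OC(C)=O)[C@H]2C3(CC3)C=CC[C@@]12C
F5 | step 1 | unsaturated spiro ketone (C6 deoxygenated; C6=C7 and C2=C3 alkenes; C8 epimers) | O=C1C(C)C=C[C@H]2C3(CC3)C=CC[C@@]12C
F6 | step 1 | saturated spiro ketone (C8 epimers) | O=C1C(C)CC[C@H]2C3(CC3)CCC[C@@]12C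
F7 | step 2 | (4aS,8aR)-2,5,5,8a-tetramethyloctahydronaphthalene-1,4-dione (C8 epimers) | O=C1C(C)CC(=O)[C@H]2C(C)(C)CCC[C@@]12C
F8 | step 2 | C6 mono-tosylhydrazone of F7 | O=C1C(C)CC(=NNS(=O)(=O)c3ccc(C)cc3)[C@H]2C(C)(C)CCC[C@@]12C
F9 | step 11 | (R)-tert-butyldimethyl[(3-methylpent-4-en-1-yl)oxy]silane | CC(C)(C)[Si](C)(C)OCC[C@@H](C)C=C
F10 | step 11 | 9-[(3S)-5-(tert-butyldimethylsilyloxy)-3-methylpentyl]-9-borabicyclo[3.3.1]nonane | CC(C)(C)[Si](C)(C)OCC[C@@H](C)CCB1C2CCCC1CCC2
F11 | step 12 | C8 allylic hydroperoxide with C9=C11 double bond (alkene geometry not defined) | CC(C)(C)[Si](C)(C)OCC[C@@H](C)CC=C1[C@]2(C)CCCC(C)(C)[C@@H]2CC[C@@]1(C)OO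
F12 | step 12 | C8 tertiary allylic alcohol with C9=C11 double bond (alkene geometry not defined) | CC(C)(C)[Si](C)(C)OCC[C@@H](C)CC=C1[C@]2(C)CCCC(C)(C)[C@@H]2CC[C@@]1(C)O
A1 | alternative 1 | 3-[(3S)-5-(tert-butyldimethylsilyloxy)-3-methylpentyl]-4-(2-chloroprop-2-enyl)-4,6,6-trimethylbicyclo[3.1.1]heptan-2-one (C4 of the labdane bridging C5 and C7) | CC(C)(C)[Si](C)(C)OCC[C@@H](C)CC[C@H]1C(=O)[C@@H]2C[C@@H](C2(C)C)[C@@]1(C)CC(Cl)=C
A2 | alternative 1 | 9-alkyl cis-decalin-8-one: cis-fused 1-[(3S)-5-(tert-butyldimethylsilyloxy)-3-methylpentyl]-5,5,8a-trimethyloctahydronaphthalen-2(1H)-one | CC(C)(C)[Si](C)(C)OCC[C@@H](C)CC[C@@H]1[C@]2(C)CCCC(C)(C)[C@@H]2CCC1=O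
A3 | alternative 2 | (S)-1-diazo-4-(2,6,6-trimethylcyclohex-2-en-1-yl)butan-2-one | [N-]=[N+]=CC(=O)CC[C@@H]1C(C)=CCCC1(C)C
A4 | alternative 2 | tricyclic cyclopropyl ketone (C1–C9–C10 cyclopropane, C8 carbonyl) | O=C1CC[C@H]2C(C)(C)CC[C@H]3[C@@H]1[C@@]23C
A5 | alternative 3 | (2E,6S)-8-(tert-butyldimethylsilyloxy)-6-methyl-2-(4-methylpent-3-en-1-yl)oct-2-enal | O=C/C(CCC=C(C)C)=C/CC[C@H](C)CCO[Si](C)(C)C(C)(C)C
A6 | alternative 3 | (E)-1-(dimethylamino)-3-(tert-butyldimethylsilyloxy)buta-1,3-diene | CN(C)/C=C/C(=C)O[Si](C)(C)C(C)(C)C
A7 | alternative 3 | 4,4,5-trisubstituted cyclohex-2-enone (ring B with C20 as aldehyde, homoprenyl group on C10, chain on C9) | CC(C)(C)[Si](C)(C)OCC[C@@H](C)CC[C@@H]1[C@](C=O)(CCC=C(C)C)C=CC(=O)C1
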